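Time stopped helping early in both runs: between 15.0 h and 30.0 h Sunday's run read from 40.4% to 41.2% of the charge, and Wednesday's from 66.3% at 20.0 h to 67.6% at 30.0 h. So I asked first where a flask stops.

common to all: left-handed substrate 0.50 M; right-handed substrate 0.50 M; gas 29 mM (held)

| run | free catalyst | remark | time |
|---|---|---|---|
| Sunday's | 2.5 mol% | run made earlier |  |
| Wednesday's | 5.6 mol% | run made earlier |  |
| flask | 3.7 mol% |  | 25 h |

| run | time / h | left-handed product / % | right-handed product / % |
|---|---|---|---|
| Sunday's | 5.00 | 20.4 | 10.1 |
| Sunday's | 10.0 | 27.3 | 12.0 |
| Sunday's | 15.0 | 25.9 | 14.5 |
| Sunday's | 20.0 | 25.2 | 13.9 |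
| Sunday's | 25.0 | 27.4 | 14.7 |
| Sunday's | 30.0 | 27.0 | 14.2 |
| Wednesday's | 2.50 | 19.5 | 9.6 |
| Wednesday's | 4.00 | 28.2 | 13.7 |
| Wednesday's | 6.00 | 34.7 | 17.6 |
| Wednesday's | 10.0 | 43.3 | 23.2 |
| Wednesday's | 20.0 | 45.0 | 21.3 |
| Wednesday's | 30.0 | 46.1 | 21.5 |

(each reading ± 1 percentage point)

- left-handed product and right-handed product together, in percent of the left-handed substrate and right-handed substrate charged together, at 25 h
- excess of left-handed product over right-handed product in the product at 25 h
- whether the exchange between left-handed substrate and right-handed substrate keeps pace with the reaction: how far the product's excess at 25 h gets from its value without exchange to its value with instant exchange (above 80% keeps pace, below 20% hardly takes part, else lags behind)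

- free catalyst is single-handed; left-handed substrate and right-handed substrate are mirror images of each other, charged as a racemate, each of them at the stated concentration
- at the start none of coupling partner is dissolved
- the numbers in the tables scatter by 1 percentage point (one standard deviation)
- candidate steps: coupling partner + free catalyst + left-handed substrate -> free catalyst + left-handed product; coupling partner + free catalyst + right-handed substrate -> free catalyst + right-handed product; left-handed substrate <-> right-handed substrate; free catalyst <-> dormant form; gas <-> coupling partner; coupling partner + free catalyst -> spent catalyst
- an excess is below zero if the other one leads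

The bench rule gives each catalyst a fixed number of turnovers, so yield should follow loading. It failed: loading rose by a ratio of 2.24, the plateau by 1.64. I tried a log instead, ln(charge over what remains at the plateau) divided by the loading. Sunday's run gave 21.2 and Wednesday's 20.1, which are close. Their mean, 20.7, I called the reach.

For the new flask at 3.7 mol% the reach pointed to a remainder of 46.5% of the charge, so I expected 53.5% by 25 h.

Each substrate is half the charge. Without exchange, the ratio of the logs of their remaining fractions should equal the selectivity factor. Wednesday's last reading gave 4.54, while its first product ratio read 2.03. So I took the exchange to keep pace, and the two last excesses averaged 33.7%.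

The forecast said 53% (49% to 57%), an excess of 33%, a little under mine, and keeps pace, holding that "the catalyst dies through the coupling partner".

The new flask gave 53.4% with an excess of 35.2%, and the exchange went 99% of the way, so it keeps pace; its reach came to 20.6.

    coupling partner + free catalyst + left-handed substrate → free catalyst + left-handed product (k = 0.230 /M²/s)
    coupling partner + free catalyst + right-handed substrate → free catalyst + right-handed product (k = 0.110 /M²/s)
    left-handed substrate ⇌ right-handed substrate (k = 0.00270 /s)
    free catalyst ⇌ dormant form (K = 26.0, k = 1.40 × 10⁻⁵ /s)
    gas ⇌ coupling partner, rate k5*(csat - [coupling partner]) (kL = 0.00170 /s)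
    coupling partner + free catalyst → spent catalyst (k = 0.00330 /M/s)

With the other concentrations as charged, coupling partner had a half-life of 0.19 h by the coupling to right-handed product alone, against 3.2 h by the step to spent catalyst alone, a ratio of 16.7. At 25.0 h the new flask held 80.1% of its catalyst spent, 19.8% dormant and 0.113% free, with 47% of each substrate left. At 1.5 mol% of free catalyst the reach gives 26.7%, and that neighbouring flask gave 27.6% at 25.0 h.

The numbers in the tables are simulated with constants of no real substance, noise included.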